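Its constants are assumed; the result is computed.

Decide at the outset to follow the D that each portion of X still has to meet, and leave X for later.

    D + G ⇌ D.G, settled at all times (K1 = 29.3 M⁻¹)
    2 D → D2 (k2 = 0.325 M⁻¹ s⁻¹)
    X + D ⇌ G + J (K3 = 0.80, k3 = 0.586 M⁻¹ s⁻¹)
    D + J ⇌ D.J, settled at all times (K4 = 35.9 M⁻¹)
X 0.030 M (fed, over 1.0 min); D 0.0900 M; time 1.0 min; the fed solution adds 1.0 times the starting volume
- amounts and yields of G count D.G too
- amounts and yields of J count D.J too
- for a step with 2 of a species take k times the square, and two of it per event
- charges are per starting volume, the dose included; the dosed solution carries all of it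
- run time (flask): 1.0 min
1. part of the X that has reacted at 1.0 min
2. share of free D in free D and D.J together, at 1.0 min

Begin with X + D by itself and hold c(D) at its charge. X then decays pseudo-first-order with a half-life of 0.22 min, short against the feed of 1.0 min, so about 69.7% of it reacts by the end of the feed.

Now add the pairing of D. Its first half-life, 0.285 min, is also shorter than the feed, so c(D) falls as a hyperbola. Call the exposure of a portion of X the rate constant of the main step times the integral of c(D) over its stay; the fraction of that portion left is exp(−exposure). Counted from the start, with t in feed times, exposure is g ln(one plus bt), where g is 0.586 M⁻¹ s⁻¹ over 2 times 0.325 M⁻¹ s⁻¹, or 0.902, and b is 2 times 0.325 M⁻¹ s⁻¹, the charge of D and the feed time, or 3.51. Solve the ends: the first portion meets the whole exposure and the last meets none. Join them by letting the portion fed at mid-feed stand for the whole charge, and c drops to 35.9%.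

Then add dilution: replace t by the logarithm of the volume over the starting volume. The whole exposure becomes 1.11, and the exposure of the mid-feed portion, the quantity to carry forward, is 0.314, so c is 27.0%. I leave out the D taken by X and the way back, and both work to lower c. It gives 0.00404 M of J, bound form counted, beside 0.0131 M of free D. Splitting J by 35.9 M⁻¹ gives fr as 91.0%.

The forecast put c at 26% (22% to 31%), below mine, and fr at 90% (87% to 93%), saying “the slow-fed X meets less and less D”. The flask gives c 25.5% and fr 90.9%.

The exposure 0.314 treats pairing as the taker of D. At 0.148 min in this flask, the ratio of D used by pairing to D used by the forward main step is 17, but at 1.00 min it is 1.0. Take the neighbour charged with 0.012 M of X: the charge of X does not enter the exposure, so 0.314 stands and c is again reckoned at 26.9%. That neighbour gives 27.6%.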